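**Retrosynthetic overview**
- The strategy rests on the two adjacent fully substituted ring carbons: C1 (CH3 and the tetraenyl chain) and C6 (CH3 and OH), with the chain anti to the C6 oxygen. This pair is what an anti 1,2-vinyl shift from a C2 carbinol onto a C1–C6 epoxide leaves behind (ring numbering: C2 = CH with the hydroxypropyl arm, C3 = alkylidene carbon).
- Late disconnections: the C14 trienyl iodide is cut from a C1 vinyl group (hydroboration, B-alkyl Suzuki–Miyaura); the C3=C(CH3)CHO unit comes from a C3 ketone through an isopropenyl carbinol and oxidative 1,3-transposition.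
- The C2 arm comes from conjugate addition to a ring enal whose formyl carbon is afterwards excised by ozonolysis; the enal comes from the C2 ketone that the vinyl shift leaves.
- The epoxy vinyl carbinol comes from 2,3-dimethylcyclohex-2-enone by CBS reduction, hydroxyl-directed epoxidation, re-oxidation and vinyl Grignard addition.
- Ring order: the only carbocycle is bought with the enone and is never opened; no ring is formed in the route.

Key step: step 5

Assumption: pseudoionone is used as the pure (3E,5E) isomer (commercial isomer mixtures are purified first); the enol ether geometry formed in step 9 and the carbinol configurations formed in steps 8 and 11 are destroyed later and are drawn arbitrarily.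

**Step 1**
Reactants: 1 2,3-dimethylcyclohex-2-en-1-one
Product: 2 (R)-2,3-dimethylcyclohex-2-en-1-ol
Conditions: (S)-2-methyl-CBS-oxazaborolidine (10 mol %), BH3·SMe2, THF, −20 °C; MeOH quench
Reagents that add atoms: none
Why: CBS reduction, in which the borane-loaded oxazaborolidine binds the ketone with the alkenyl arm as the large group and delivers hydride to one carbonyl face, so the (S)-catalyst should give the (R)-carbinol at C2, the only source of absolute configuration for the ring.

**Step 2**
Reactants: 2 (R)-2,3-dimethylcyclohex-2-en-1-ol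
Product: 3 (1R,2R,6S)-1,6-dimethyl-7-oxabicyclo[4.1.0]heptan-2-ol (epoxide cis to the hydroxyl)
Conditions: VO(acac)2 (3 mol %), t-BuOOH (decane), CH2Cl2, 0 °C → rt
Reagents that add atoms: tert-butyl hydroperoxide, CC(C)(C)OO
Why: Hydroxyl-directed epoxidation, in which the vanadium alkoxide–peroxide complex delivers oxygen to the electron-rich tetrasubstituted alkene on the face of the hydroxyl, so the C1 and C6 epoxide carbons are set cis to the C2 oxygen.

**Step 3**
Reactants: 3 (1R,2R,6S)-1,6-dimethyl-7-oxabicyclo[4.1.0]heptan-2-ol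
Product: 4 (1S,6S)-1,6-dimethyl-7-oxabicyclo[4.1.0]heptan-2-one
Conditions: Pr4N[RuO4] (5 mol %), N-methylmorpholine N-oxide, 4 Å MS, CH2Cl2, rt
Reagents that add atoms: none
Why: Ley–Griffith oxidation under neutral conditions should return the ketone without opening the acid-sensitive tetrasubstituted epoxide, the carbinol centre having already relayed its configuration to the epoxide.

**Step 4**
Reactants: 4 (1S,6S)-1,6-dimethyl-7-oxabicyclo[4.1.0]heptan-2-one; 5 vinylmagnesium bromide
Product: 6 (1R,2S,6S)-2-ethenyl-1,6-dimethyl-7-oxabicyclo[4.1.0]heptan-2-ol (vinyl trans to the epoxide oxygen)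
Conditions: THF, −78 °C; aq. NH4Cl
Reagents that add atoms: none
Why: Grignard 1,2-addition, in which the nucleophile should approach the carbonyl anti to the polar epoxide C–O bond (the oxygen shields its own face while the two methyl groups lie near the ring plane), placing vinyl trans and the new hydroxyl cis to the epoxide oxygen at C2, as is usual for additions to 2,3-epoxycycloalkanones.

**Step 5**
Reactants: 6 (1R,2S,6S)-2-ethenyl-1,6-dimethyl-7-oxabicyclo[4.1.0]heptan-2-ol
Product: 7 (2R,3S)-2-ethenyl-3-hydroxy-2,3-dimethylcyclohexan-1-one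
Conditions: BF3·OEt2 (0.3 equiv), CH2Cl2, −78 → −40 °C; Et3N then aq. NaHCO3
Reagents that add atoms: none
Why: BF3 binds the epoxide oxygen and the C1–O bond breaks while the vinyl group on the carbinol carbon C2, which is trans to that bond and close to antiperiplanar in the half-chair with vinyl pseudoaxial, moves with its bonding pair onto the rear of C1 as the carbinol oxygen closes to the C2 carbonyl; this is the semipinacol rearrangement of a 2,3-epoxy alcohol to a β-hydroxy ketone with an α-quaternary carbon, an established reaction type. No ring is formed, since the cyclohexane is carried through intact. C1 is created with inversion (vinyl enters opposite the departing oxygen) and C6 keeps its C–O bond, so the C1/C6 relative configuration (vinyl anti to the C6 oxygen) follows from the cis epoxide and the trans vinyl group, and the absolute configuration follows from step 1. The step needs vinyl migration to C1 in preference to ring-bond migration (ring contraction), opening at the equally tertiary C6, or elimination. This is secured because the ring bond C2–C3 is held roughly orthogonal to the C1–O bond and cannot migrate in concert, the hydroxyl lone-pair push makes cleavage at the carbon next to the carbinol concerted with carbonyl formation, and an sp2 group shifts readily to a tertiary terminus at low temperature. The C2 ketone that remains is the handle for C2 and C3.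

**Step 6**
Reactants: 7 (2R,3S)-2-ethenyl-3-hydroxy-2,3-dimethylcyclohexan-1-one
Product: 8 (2R,3S)-2-ethenyl-2,3-dimethyl-3-(triethylsilyloxy)cyclohexan-1-one
Conditions: Et3SiOTf, 2,6-lutidine, CH2Cl2, −78 → 0 °C
Reagents that add atoms: triethylsilyl trifluoromethanesulfonate, CC[Si](CC)(CC)OS(=O)(=O)C(F)(F)F
Why: Silylation of the tertiary aldol hydroxyl with a silyl triflate and a hindered base masks it against retro-aldol cleavage in the basic and hydridic steps that follow.

**Step 7**
Reactants: 8 (2R,3S)-2-ethenyl-2,3-dimethyl-3-(triethylsilyloxy)cyclohexan-1-one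
Product: 9 (2R,3S,6E)-6-[(dimethylamino)methylidene]-2-ethenyl-2,3-dimethyl-3-(triethylsilyloxy)cyclohexan-1-one
Conditions: t-BuOCH(NMe2)2, toluene, 100 °C
Reagents that add atoms: tert-butoxybis(dimethylamino)methane, CC(C)(C)OC(N(C)C)N(C)C
Why: Aminomethylenation, in which the aminal ester ionises to a formamidinium ion and tert-butoxide that condense at the only enolisable position, the C3 methylene (C1 is quaternary), to give the (E)-enaminone.

**Step 8**
Reactants: 9 (2R,3S,6E)-6-[(dimethylamino)methylidene]-2-ethenyl-2,3-dimethyl-3-(triethylsilyloxy)cyclohexan-1-one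
Product: 11 (3S,4S)-3-ethenyl-3,4-dimethyl-4-(triethylsilyloxy)cyclohex-1-ene-1-carbaldehyde, via amino allylic alcohol 10 (not isolated)
Conditions: LiAlH4, Et2O, −20 → 0 °C; then 10% aq. citric acid, THF, 0 °C → rt
Reagents that add atoms: water, O
Why: 1,2-Hydride reduction of the vinylogous amide carbonyl, then acid-induced loss of water through the conjugated iminium ion and its hydrolysis, gives the transposed enal (a reductive carbonyl transposition) and destroys the transient C2 carbinol centre.

**Step 9**
Reactants: 11 (3S,4S)-3-ethenyl-3,4-dimethyl-4-(triethylsilyloxy)cyclohex-1-ene-1-carbaldehyde; 12 (3-bromopropoxy)(tert-butyl)dimethylsilane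
Product: 14 (E)-[(2R,3S,4S)-2-[3-(tert-butyldimethylsilyloxy)propyl]-3-ethenyl-3,4-dimethyl-4-(triethylsilyloxy)cyclohexylidene]methyl trimethylsilyl ether, via Grignard reagent 13 (not isolated)
Conditions: 12, Mg, THF, rt; then CuBr·SMe2 (10 mol %), HMPA (or DMPU), THF, −78 °C, 11 + Me3SiCl; Et3N, cold aq. NaHCO3 work-up
Reagents that add atoms: chlorotrimethylsilane, C[Si](C)(C)Cl
Why: Copper-catalysed conjugate addition of a Grignard reagent to an enal with chlorosilane acceleration and O-silyl trapping, in which the alkyl group should enter C2 axially on the half-chair that keeps the C6 methyl equatorial and the C1 vinyl pseudoaxial, that is anti to vinyl and on the face of the C6 oxygen, which sets C2.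

**Step 10**
Reactants: 14 the trimethylsilyl enol ether of step 9
Product: 16 (2S,3S,4S)-2-[3-(tert-butyldimethylsilyloxy)propyl]-3-ethenyl-3,4-dimethyl-4-(triethylsilyloxy)cyclohexan-1-one, via ozonide 15 (not isolated)
Conditions: O3 (1 equiv, Sudan Red 7B end-point), pyridine (trace), CH2Cl2, −78 °C; then Me2S, −78 °C → rt
Reagents that add atoms: ozone, [O-][O+]=O
Why: Ozonolysis, in which electrophilic ozone should react far faster with the electron-rich silyl enol ether than with the hindered monosubstituted vinyl group, so one equivalent at low temperature excises the temporary formyl carbon as trimethylsilyl formate and leaves the C3 ketone without disturbing the epimerisable C2 centre.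

**Step 11**
Reactants: 16 the C3 ketone of step 10; 17 2-bromopropene
Product: 20 (1R,2S,3S,4S)-2-[3-(tert-butyldimethylsilyloxy)propyl]-3-ethenyl-3,4-dimethyl-1-(prop-1-en-2-yl)-4-(triethylsilyloxy)cyclohexan-1-ol, via isopropenyllithium 18 (not isolated), via isopropenylcerium dichloride 19 (not isolated)
Conditions: 17, t-BuLi (2 equiv), Et2O, −78 °C; CeCl3, THF, −78 °C; then 16, −78 → −40 °C; aq. NH4Cl
Reagents that add atoms: none
Why: Bromine–lithium exchange, transmetalation to cerium and 1,2-addition, in which the weakly basic organocerium reagent should add to the hindered enolisable ketone without epimerising C2 (equatorial attack expected), the new carbinol configuration being of no consequence.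

**Step 12**
Reactants: 20 the tertiary isopropenyl carbinol of step 11
Product: 21 (2Z)-2-[(2R,3S,4S)-2-[3-(tert-butyldimethylsilyloxy)propyl]-3-ethenyl-3,4-dimethyl-4-(triethylsilyloxy)cyclohexylidene]propanal
Conditions: [C5H5NH][CrO3Cl] (3 equiv), 4 Å MS, CH2Cl2, rt
Reagents that add atoms: pyridinium chlorochromate [C5H5NH][CrO3Cl], [O-][Cr](=O)(=O)Cl.c1cc[nH+]cc1
Why: Babler–Dauben oxidative transposition, in which the chromate ester of the tertiary allylic alcohol undergoes a [3,3] shift to the primary allylic chromate that is oxidised to the conjugated aldehyde; the rotamer of the isopropenyl group in the shift decides the geometry of the new tetrasubstituted alkene, for which no secure preference can be claimed, so the (Z)-isomer is to be separated from any (E)-isomer here or after step 13.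

**Step 13**
Reactants: 21 the (Z)-enal of step 12
Product: 22 (2Z)-2-[(2R,3S,4S)-2-[3-(tert-butyldimethylsilyloxy)propyl]-3-ethenyl-3,4-dimethyl-4-(triethylsilyloxy)cyclohexylidene]propan-1-ol
Conditions: NaBH4, CeCl3·7H2O, MeOH, −20 °C
Reagents that add atoms: none
Why: Luche 1,2-reduction masks the aldehyde, which would otherwise consume the borane of step 17, without moving the alkene or changing its geometry.

**Step 14**
Reactants: 22 the (Z)-allylic alcohol of step 13
Product: 23 tert-butyldimethylsilyl ether of 22 (three silyl ethers, free C1 vinyl)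
Conditions: t-BuMe2SiCl, imidazole, DMF, rt
Reagents that add atoms: tert-butyldimethylsilyl chloride, CC(C)(C)[Si](C)(C)Cl
Why: Standard silylation of the unhindered primary allylic alcohol with a silyl chloride and imidazole.

**Step 15**
Reactants: 24 (3E,5E)-6,10-dimethylundeca-3,5,9-trien-2-one (pseudoionone)
Product: 26 (3E,5E)-6,10-dimethylundeca-3,5,9-trien-1-yne, via enol phosphate 25 (not isolated)
Conditions: LiN(i-Pr)2 (1.05 equiv), THF, −78 °C; ClP(O)(OEt)2, −78 °C → rt; then LiN(i-Pr)2 (2.3 equiv), −78 °C → rt
Reagents that add atoms: none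
Why: One-pot methyl ketone to alkyne conversion, in which kinetic deprotonation at the methyl group gives the cross-conjugated enolate, O-phosphorylation gives the enol phosphate and excess amide base eliminates diethyl phosphate to the terminal alkyne, leaving the (E,E)-diene untouched.

**Step 16**
Reactants: 26 (3E,5E)-6,10-dimethylundeca-3,5,9-trien-1-yne
Product: 28 (1E,3E,5E)-1-iodo-2,6,10-trimethylundeca-1,3,5,9-tetraene, via alkenylalane 27 (not isolated)
Conditions: Me3Al (2 equiv), Cp2ZrCl2 (0.3 equiv), CH2Cl2, 0 °C → rt; then I2, THF, −30 → 0 °C, dark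
Reagents that add atoms: trimethylaluminium, C[Al](C)C; iodine, II
Why: Zirconium-catalysed carboalumination adds methyl and aluminium syn across the terminal alkyne with aluminium at the terminus, and iodinolysis of the C–Al bond with retention should give the (E)-alkenyl iodide.

**Step 17**
Reactants: 23 the tris-silyl ether with free vinyl from step 14; 28 (1E,3E,5E)-1-iodo-2,6,10-trimethylundeca-1,3,5,9-tetraene
Product: 30 tris-silyl ether of the reduced target (C6 triethylsilyl ether and two tert-butyldimethylsilyl ethers), via B-alkyl borane 29 (not isolated)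
Conditions: 9-BBN dimer, THF, 0 °C → rt; then aq. Cs2CO3, 28, PdCl2(dppf) (5 mol %), AsPh3, DMF, rt, dark
Reagents that add atoms: none
Why: 9-BBN should hydroborate only the monosubstituted C1 vinyl group (anti-Markovnikov, the tetrasubstituted alkene being inert), and the B-alkyl Suzuki–Miyaura coupling joins the primary alkylborane to the alkenyl iodide with retention of its geometry, the triene being added only after hydroboration is complete.

**Step 18**
Reactants: 30 the tris-silyl ether of step 17
Product: 31 (2Z)-2-[(2R,3S,4S)-4-hydroxy-2-(3-hydroxypropyl)-3,4-dimethyl-3-[(3E,5E,7E)-4,8,12-trimethyltrideca-3,5,7,11-tetraen-1-yl]cyclohexylidene]propan-1-ol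
Conditions: Bu4NF, THF, 0 → 40 °C
Reagents that add atoms: none
Why: Fluoride-induced cleavage of all three silyl ethers, the hindered tertiary triethylsilyl ether being the slowest.

**Step 19**
Reactants: 31 the triol of step 18
Product: 32 CNP0237252.1, (2Z)-2-[(2R,3S,4S)-4-hydroxy-2-(3-hydroxypropyl)-3,4-dimethyl-3-[(3E,5E,7E)-4,8,12-trimethyltrideca-3,5,7,11-tetraen-1-yl]cyclohexylidene]propanal
Conditions: MnO2 (excess), CH2Cl2, rt, dark
Reagents that add atoms: none
Why: MnO2 oxidises allylic alcohols selectively, so only the allylic primary hydroxyl should become the aldehyde while the saturated primary and the tertiary hydroxyl remain.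

**Compound list**
1 | 2,3-dimethylcyclohex-2-en-1-one | CC1=C(C)C(=O)CCC1 | starting material
2 | (R)-2,3-dimethylcyclohex-2-en-1-ol | CC1=C(C)[C@H](O)CCC1 | intermediate
3 | (1R,2R,6S)-1,6-dimethyl-7-oxabicyclo[4.1.0]heptan-2-ol | O[C@@H]1CCC[C@]2(C)O[C@]12C | intermediate
4 | (1S,6S)-1,6-dimethyl-7-oxabicyclo[4.1.0]heptan-2-one | O=C1CCC[C@]2(C)O[C@]12C | intermediate
5 | vinylmagnesium bromide | C=C[Mg]Br | starting material
6 | (1R,2S,6S)-2-ethenyl-1,6-dimethyl-7-oxabicyclo[4.1.0]heptan-2-ol | C=C[C@@]1(O)CCC[C@]2(C)O[C@]12C | intermediate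
7 | (2R,3S)-2-ethenyl-3-hydroxy-2,3-dimethylcyclohexan-1-one | C=C[C@@]1(C)C(=O)CCC[C@]1(C)O | intermediate
8 | (2R,3S)-2-ethenyl-2,3-dimethyl-3-(triethylsilyloxy)cyclohexan-1-one | C=C[C@@]1(C)C(=O)CCC[C@]1(C)O[Si](CC)(CC)CC | intermediate
9 | (2R,3S,6E)-6-[(dimethylamino)methylidene]-2-ethenyl-2,3-dimethyl-3-(triethylsilyloxy)cyclohexan-1-one | C=C[C@@]1(C)C(=O)/C(=C/N(C)C)CC[C@]1(C)O[Si](CC)(CC)CC | intermediate
10 | (2S,3S,6E)-6-[(dimethylamino)methylidene]-2-ethenyl-2,3-dimethyl-3-(triethylsilyloxy)cyclohexan-1-ol, carbinol epimers | C=C[C@@]1(C)C(O)/C(=C/N(C)C)CC[C@]1(C)O[Si](CC)(CC)CC | intermediate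
11 | (3S,4S)-3-ethenyl-3,4-dimethyl-4-(triethylsilyloxy)cyclohex-1-ene-1-carbaldehyde | C=C[C@@]1(C)C=C(C=O)CC[C@]1(C)O[Si](CC)(CC)CC | intermediate
12 | (3-bromopropoxy)(tert-butyl)dimethylsilane | BrCCCO[Si](C)(C)C(C)(C)C | starting material
13 | [3-(tert-butyldimethylsilyloxy)propyl]magnesium bromide | Br[Mg]CCCO[Si](C)(C)C(C)(C)C | intermediate
14 | (E)-[(2R,3S,4S)-2-[3-(tert-butyldimethylsilyloxy)propyl]-3-ethenyl-3,4-dimethyl-4-(triethylsilyloxy)cyclohexylidene]methyl trimethylsilyl ether | C=C[C@@]1(C)[C@H](CCCO[Si](C)(C)C(C)(C)C)/C(=C/O[Si](C)(C)C)CC[C@]1(C)O[Si](CC)(CC)CC | intermediate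
15 | ozonide of 14 (spiro 1,2,4-trioxolane at C3 carrying the trimethylsilyloxy group on the acetal carbon) | C=C[C@@]1(C)[C@H](CCCO[Si](C)(C)C(C)(C)C)C2(CC[C@]1(C)O[Si](CC)(CC)CC)OOC(O[Si](C)(C)C)O2 | intermediate
16 | (2S,3S,4S)-2-[3-(tert-butyldimethylsilyloxy)propyl]-3-ethenyl-3,4-dimethyl-4-(triethylsilyloxy)cyclohexan-1-one | C=C[C@@]1(C)[C@H](CCCO[Si](C)(C)C(C)(C)C)C(=O)CC[C@]1(C)O[Si](CC)(CC)CC | intermediate
17 | 2-bromopropene | CC(Br)=C | starting material
18 | isopropenyllithium (prop-1-en-2-yllithium) | [Li]C(C)=C | intermediate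
19 | isopropenylcerium dichloride (dichloro(prop-1-en-2-yl)cerium) | CC(=C)[Ce](Cl)Cl | intermediate
20 | (1R,2S,3S,4S)-2-[3-(tert-butyldimethylsilyloxy)propyl]-3-ethenyl-3,4-dimethyl-1-(prop-1-en-2-yl)-4-(triethylsilyloxy)cyclohexan-1-ol | C=C[C@@]1(C)[C@H](CCCO[Si](C)(C)C(C)(C)C)[C@@](O)(C(C)=C)CC[C@]1(C)O[Si](CC)(CC)CC | intermediate
21 | (2Z)-2-[(2R,3S,4S)-2-[3-(tert-butyldimethylsilyloxy)propyl]-3-ethenyl-3,4-dimethyl-4-(triethylsilyloxy)cyclohexylidene]propanal | C=C[C@@]1(C)[C@H](CCCO[Si](C)(C)C(C)(C)C)/C(=C(/C)C=O)CC[C@]1(C)O[Si](CC)(CC)CC | intermediate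
22 | (2Z)-2-[(2R,3S,4S)-2-[3-(tert-butyldimethylsilyloxy)propyl]-3-ethenyl-3,4-dimethyl-4-(triethylsilyloxy)cyclohexylidene]propan-1-ol | C=C[C@@]1(C)[C@H](CCCO[Si](C)(C)C(C)(C)C)/C(=C(/C)CO)CC[C@]1(C)O[Si](CC)(CC)CC | intermediate
23 | tert-butyldimethylsilyl ether of 22 | C=C[C@@]1(C)[C@H](CCCO[Si](C)(C)C(C)(C)C)/C(=C(/C)CO[Si](C)(C)C(C)(C)C)CC[C@]1(C)O[Si](CC)(CC)CC | intermediate
24 | (3E,5E)-6,10-dimethylundeca-3,5,9-trien-2-one (pseudoionone) | CC(C)=CCC/C(C)=C/C=C/C(C)=O | starting material
25 | diethyl (3E,5E)-6,10-dimethylundeca-1,3,5,9-tetraen-2-yl phosphate | CC(C)=CCC/C(C)=C/C=C/C(=C)OP(=O)(OCC)OCC | intermediate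
26 | (3E,5E)-6,10-dimethylundeca-3,5,9-trien-1-yne | CC(C)=CCC/C(C)=C/C=C/C#C | intermediate
27 | dimethyl[(1E,3E,5E)-2,6,10-trimethylundeca-1,3,5,9-tetraen-1-yl]alane | CC(C)=CCC/C(C)=C/C=C/C(C)=C/[Al](C)C | intermediate
28 | (1E,3E,5E)-1-iodo-2,6,10-trimethylundeca-1,3,5,9-tetraene | CC(C)=CCC/C(C)=C/C=C/C(C)=C/I | intermediate
29 | B-alkyl-9-borabicyclo[3.3.1]nonane from 23 (boron on the terminal carbon of the former vinyl group) | C1CCC2CCCC1B2CC[C@@]3(C)[C@H](CCCO[Si](C)(C)C(C)(C)C)/C(=C(/C)CO[Si](C)(C)C(C)(C)C)CC[C@]3(C)O[Si](CC)(CC)CC | intermediate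
30 | tris-silyl ether of triol 31 (C6 triethylsilyl ether, two primary tert-butyldimethylsilyl ethers) | CC(C)=CCC/C(C)=C/C=C/C(C)=C/CC[C@@]1(C)[C@H](CCCO[Si](C)(C)C(C)(C)C)/C(=C(/C)CO[Si](C)(C)C(C)(C)C)CC[C@]1(C)O[Si](CC)(CC)CC | intermediate
31 | (2Z)-2-[(2R,3S,4S)-4-hydroxy-2-(3-hydroxypropyl)-3,4-dimethyl-3-[(3E,5E,7E)-4,8,12-trimethyltrideca-3,5,7,11-tetraen-1-yl]cyclohexylidene]propan-1-ol | CC(C)=CCC/C(C)=C/C=C/C(C)=C/CC[C@@]1(C)[C@H](CCCO)/C(=C(/C)CO)CC[C@]1(C)O | intermediate
32 | CNP0237252.1, (2Z)-2-[(2R,3S,4S)-4-hydroxy-2-(3-hydroxypropyl)-3,4-dimethyl-3-[(3E,5E,7E)-4,8,12-trimethyltrideca-3,5,7,11-tetraen-1-yl]cyclohexylidene]propanal | CC(C)=CCC/C(C)=C/C=C/C(C)=C/CC[C@@]1(C)[C@H](CCCO)/C(=C(/C)C=O)CC[C@]1(C)O | target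

**Step count and risks**
Total step count: 19. Longest linear sequence: 17 steps (steps 1–14 and 17–19); the iodide branch is 2 steps (15 and 16).

Steps most likely to fail:

1. Step 9. The organocopper reagent may attack C2 from the vinyl-bearing face or with little facial preference, or add 1,2 to the aldehyde, because the β-carbon sits next to the quaternary C1. Fallback (exchange of the roles of carbon and hydrogen at C2): the route is left at enaminone 9. Grignard reagent 13 is transmetalated with CeCl3 to dichloro[3-(tert-butyldimethylsilyloxy)propyl]cerium F1, which adds to the C2 carbonyl of 9 to give the tertiary amino alcohol adduct F2. Aqueous citric acid then removes water and dimethylamine to give the C2-alkylated enal (3S,4S)-2-[3-(tert-butyldimethylsilyloxy)propyl]-3-ethenyl-3,4-dimethyl-4-(triethylsilyloxy)cyclohex-1-ene-1-carbaldehyde F3. Conjugate reduction of F3 with [(Ph3P)CuH]6 and Me3SiCl delivers hydride to C2 and returns the route at silyl enol ether 14. Hydride should follow the same facial bias as the carbon nucleophile, so this sequence gives the C2 epimer opposite to the one formed in step 9 and supplies the required epimer exactly when step 9 fails through wrong facial preference.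

2. Step 12. The hindered tertiary carbinol may ionise and lose water instead of forming the chromate ester, and the [3,3] shift may place the formyl carbon on the C4 side of the new tetrasubstituted alkene (poor or wrong geometric selectivity). Fallback (redox-neutral transposition under thermodynamic control): the route is left at carbinol 20. Ph3SiOReO3 (catalytic, Et2O, 0 °C) isomerises 20 directly to the primary allylic alcohols, 22 and its geometric isomer (2E)-2-[(2R,3S,4S)-2-[3-(tert-butyldimethylsilyloxy)propyl]-3-ethenyl-3,4-dimethyl-4-(triethylsilyloxy)cyclohexylidene]propan-1-ol F4, which are separated. F4 is returned to the same catalyst, which re-equilibrates it through 20, so the material is funnelled to 22, where the route is rejoined without passing through enal 21.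

3. Step 5. The Lewis acid may open the epoxide at C6 (elimination or a shift toward C6), or adventitious Brønsted acid may cleave the β-hydroxy ketone by retro-aldol reaction, instead of the concerted vinyl shift. Fallback (rearrangement of the O-silyl ether with silyl transfer): the route is left at 6. Et3SiOTf and 2,6-lutidine give the O-triethylsilyl ether of 6 F5. With the bulky aluminium Lewis acid MeAl(OAr)2 (Ar = 4-bromo-2,6-di-tert-butylphenyl; CH2Cl2, −78 °C), F5 should undergo the same anti vinyl shift, the silyl group passing from the oxocarbenium oxygen to the C6 alkoxide. This gives 8 directly, where the route is rejoined (steps 5 and 6 merged).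

Further compounds
F1 | step 9 | dichloro[3-(tert-butyldimethylsilyloxy)propyl]cerium | Cl[Ce](Cl)CCCO[Si](C)(C)C(C)(C)C
F2 | step 9 | tertiary amino alcohol adduct, 1-[3-(tert-butyldimethylsilyloxy)propyl]-6-[(dimethylamino)methylidene]-2-ethenyl-2,3-dimethyl-3-(triethylsilyloxy)cyclohexan-1-ol (carbinol epimers) | C=C[C@@]1(C)C(O)(CCCO[Si](C)(C)C(C)(C)C)/C(=C/N(C)C)CC[C@]1(C)O[Si](CC)(CC)CC
F3 | step 9 | (3S,4S)-2-[3-(tert-butyldimethylsilyloxy)propyl]-3-ethenyl-3,4-dimethyl-4-(triethylsilyloxy)cyclohex-1-ene-1-carbaldehyde | C=C[C@@]1(C)C(CCCO[Si](C)(C)C(C)(C)C)=C(C=O)CC[C@]1(C)O[Si](CC)(CC)CC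
F4 | step 12 | (2E)-2-[(2R,3S,4S)-2-[3-(tert-butyldimethylsilyloxy)propyl]-3-ethenyl-3,4-dimethyl-4-(triethylsilyloxy)cyclohexylidene]propan-1-ol | C=C[C@@]1(C)[C@H](CCCO[Si](C)(C)C(C)(C)C)/C(=C(\C)CO)CC[C@]1(C)O[Si](CC)(CC)CC
F5 | step 5 | O-triethylsilyl ether of 6 | C=C[C@@]1(O[Si](CC)(CC)CC)CCC[C@]2(C)O[C@]12C
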